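**Retrosynthetic overview**
- Both acetates come from a 6-hydroxy-17-acetoxy-7-ene. Its axial C6–O is set by hydride attack on a 6-oxo-7-ene from the face away from the C10 methyl, and that enone comes from a C8 tertiary allylic carbinol by oxidative 1,3-transposition.
- Key C8–C17 bond: a hydroxymethyl anion equivalent (formaldehyde with reversed polarity) adds to the C8 carbonyl of a bicyclic enone.
- C9–C11 bond: alkylation of that enone with an (E)-dienyl bromide; C9 is fixed by kinetic protonation.
- Ring B is closed last, by aldol condensation of a C6 aldehyde with a C8 methyl ketone; ring A comes ready-made from 2,2,6-trimethylcyclohexanone.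
- C10 is set by palladium-catalysed decarboxylative asymmetric allylation; the C6 carbon is added by epoxide-to-aldehyde homologation.

Assumption: positions are cited in labdane numbering (decalin C1–C10, C17 on C8, side chain C11–C16 on C9, C20 on C10), and (S)-t-BuPHOX is taken to give the (S)-ketone of step 2 as it does for 2-allyl-2-methylcyclohexanone (otherwise the (R)-ligand is used).

Step 1
Reactants: 1 2,2,6-trimethylcyclohexan-1-one (racemic); 2 prop-2-en-1-yl carbonochloridate (allyl chloroformate)
Product: 3 prop-2-en-1-yl 2,6,6-trimethylcyclohex-1-en-1-yl carbonate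
Conditions: LiN(SiMe3)2, THF, 0 °C; then 2, −78 °C to rt
Reagents that add atoms: none
Why: Enolate O-acylation: 1 can enolise only toward C6, so a single tetrasubstituted lithium enolate forms and is trapped on oxygen by the chloroformate; the stereocentre of racemic 1 is erased and none is formed.

Step 2
Reactants: 3 prop-2-en-1-yl 2,6,6-trimethylcyclohex-1-en-1-yl carbonate
Product: 4 (6S)-2,2,6-trimethyl-6-(prop-2-en-1-yl)cyclohexan-1-one
Conditions: Pd2(dba)3 (2.5 mol %), (S)-t-BuPHOX (6.25 mol %), THF, 25 °C
Reagents that add atoms: none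
Why: Decarboxylative asymmetric allylic alkylation (Tsuji–Stoltz): zerovalent palladium ionises the allyl carbonate, CO2 is lost, and the enolate recombines with the π-allyl fragment inside the chiral PHOX pocket, which sets the quaternary centre (C10) as S with about 90% ee precedented for this substrate.

Step 3
Reactants: 4 (6S)-2,2,6-trimethyl-6-(prop-2-en-1-yl)cyclohexan-1-one
Product: 5 (8S)-4,4,8-trimethyl-8-(prop-2-en-1-yl)-1-oxaspiro[2.5]octane (both epimers at the spiro carbon)
Conditions: Me3S+ I−, n-BuLi, THF, −10 °C to rt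
Reagents that add atoms: trimethylsulfonium iodide C[S+](C)C.[I-]
Why: Corey–Chaykovsky epoxidation: the small sulfonium ylide adds to the non-enolisable carbonyl between the two quaternary carbons and closes to the spiro-epoxide; the new spiro centre forms as a mixture that does not matter because it is destroyed in steps 4 and 6.

Step 4
Reactants: 5 (8S)-4,4,8-trimethyl-8-(prop-2-en-1-yl)-1-oxaspiro[2.5]octane
Product: 6 (6S)-2,2,6-trimethyl-6-(prop-2-en-1-yl)cyclohexane-1-carbaldehyde (both C1 epimers)
Conditions: BF3·OEt2 (0.2 equiv), CH2Cl2, −78 °C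
Reagents that add atoms: none
Why: Meinwald (semipinacol) rearrangement: the Lewis acid opens the epoxide at the tertiary carbon and a hydride shifts from the CH2O carbon to give the aldehyde (C6); the new α-CH (C5) forms as both epimers and is corrected in step 6.

Step 5
Reactants: 6 (6S)-2,2,6-trimethyl-6-(prop-2-en-1-yl)cyclohexane-1-carbaldehyde
Product: 7 (6S)-2,2,6-trimethyl-6-(2-oxopropyl)cyclohexane-1-carbaldehyde (both C1 epimers)
Conditions: PdCl2 (10 mol %), CuCl (1 equiv), O2 (1 atm), DMF/H2O 7:1, rt
Reagents that add atoms: water O (its oxygen becomes the ketone oxygen); dioxygen O=O (terminal oxidant)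
Why: Tsuji–Wacker oxidation: divalent palladium effects Markovnikov hydroxypalladation of the terminal alkene and the enol collapses to the methyl ketone (precedented on the parent ketone 4), leaving the hindered aldehyde and the stereocentre untouched.

Step 6
Reactants: 7 (6S)-2,2,6-trimethyl-6-(2-oxopropyl)cyclohexane-1-carbaldehyde
Product: 8 (4aR,8aS)-5,5,8a-trimethyl-4a,5,6,7,8,8a-hexahydronaphthalen-2(1H)-one
Conditions: KOH, MeOH, 60 °C
Reagents that add atoms: none
Why: Intramolecular aldol condensation: the methyl ketone enolate (C7) attacks the aldehyde (C6), the only six-membered option, and dehydration gives the enone and closes ring B; under the basic conditions C5 equilibrates through the aldehyde enolate and the extended enolate of the product to the trans-fused bicycle (H5 anti to the C10 methyl).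

Step 7
Reactants: 9 (2E)-3-methylpent-2-en-4-yn-1-ol
Product: 10 (2E)-3-methylpenta-2,4-dien-1-ol
Conditions: H2 (1 atm), Pd/CaCO3 poisoned with Pb(OAc)2, quinoline, EtOAc, rt
Reagents that add atoms: none
Why: Lindlar-type semihydrogenation stops at the alkene, turning the terminal alkyne into the vinyl group without touching the existing E trisubstituted double bond.

Step 8
Reactants: 10 (2E)-3-methylpenta-2,4-dien-1-ol
Product: 11 (3E)-5-bromo-3-methylpenta-1,3-diene
Conditions: PBr3 (0.4 equiv), Et2O, −10 °C; used at once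
Reagents that add atoms: phosphorus tribromide BrP(Br)Br
Why: Bromination of a primary allylic alcohol with PBr3: SN2 displacement of the intermediate phosphite keeps the E geometry of the diene.

Step 9
Reactants: 8 (4aR,8aS)-5,5,8a-trimethyl-4a,5,6,7,8,8a-hexahydronaphthalen-2(1H)-one; 11 (3E)-5-bromo-3-methylpenta-1,3-diene
Product: 13 (5R,9S,10R,12E)-17-norlabda-6,12,14-trien-8-one, via C9-epimeric ketone 12 (not isolated)
Conditions: LiN(iPr)2 (1.05 equiv), THF, −78 °C; 11 (1.0 equiv), DMPU, −78 to −20 °C; then LiN(iPr)2 (1.3 equiv), −78 to −30 °C; AcOH, −95 °C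
Reagents that add atoms: none
Why: Kinetic α′-alkylation of an enone enolate: the bromide enters C9 anti to the angular methyl to give the 9-epimer 12, which is re-enolised in the same flask to the tetrasubstituted enolate and protonated under kinetic control, again anti to the angular methyl, so that H9 ends trans and the side chain cis to that methyl as in the target.

Step 10
Reactants: 13 (5R,9S,10R,12E)-17-norlabda-6,12,14-trien-8-one
Product: 15 (5R,8R,9S,10R,12E)-labda-6,12,14-triene-8,17-diol, via silyl carbinol 14 (not isolated)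
Conditions: (iPrO)Me2SiCH2MgCl [from (iPrO)Me2SiCH2Cl and Mg], CeCl3, THF, −78 to 0 °C; then KF, KHCO3, 30% H2O2, THF/MeOH, rt
Reagents that add atoms: {[dimethyl(propan-2-yloxy)silyl]methyl}magnesium chloride CC(C)O[Si](C)(C)C[Mg]Cl; hydrogen peroxide OO
Why: Nucleophilic hydroxymethylation (Tamao): the silylmethyl Grignard reagent is a hydroxymethyl anion equivalent, that is formaldehyde with reversed polarity, so the C8–C17 bond joins two carbons that are both normally electrophilic; cerium-assisted 1,2-addition occurs anti to the angular methyl and Tamao–Fleming oxidation turns C–Si into C–OH, while the C8 configuration is irrelevant because it is lost in step 12.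

Step 11
Reactants: 15 (5R,8R,9S,10R,12E)-labda-6,12,14-triene-8,17-diol
Product: 16 (5R,8R,9S,10R,12E)-8-hydroxylabda-6,12,14-trien-17-yl acetate
Conditions: Ac2O, pyridine, CH2Cl2, 0 °C
Reagents that add atoms: acetic anhydride CC(=O)OC(C)=O
Why: Chemoselective esterification: the primary hydroxyl is acetylated while the hindered tertiary allylic hydroxyl stays free for the transposition.

Step 12
Reactants: 16 (5R,8R,9S,10R,12E)-8-hydroxylabda-6,12,14-trien-17-yl acetate
Product: 17 (5R,9S,10S,12E)-6-oxolabda-7,12,14-trien-17-yl acetate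
Conditions: pyridinium chlorochromate [C5H5NH][CrO3Cl], NaOAc, 4 Å sieves, CH2Cl2, rt
Reagents that add atoms: pyridinium chlorochromate [O-][Cr](=O)(=O)Cl.c1cc[nH+]cc1
Why: Dauben–Babler oxidative 1,3-transposition: the tertiary allylic chromate ester undergoes a [3,3] shift to the secondary chromate at C6, which is oxidised to the enone, moving oxygen from C8 to C6 and the double bond to C7–C8; the buffered, non-basic medium leaves the vinylogously acidic C9–H and the diene alone.

Step 13
Reactants: 17 (5R,9S,10S,12E)-6-oxolabda-7,12,14-trien-17-yl acetate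
Product: 18 (5R,6S,9S,10S,12E)-6-hydroxylabda-7,12,14-trien-17-yl acetate
Conditions: NaBH4, CeCl3·7H2O, MeOH, −20 to 0 °C
Reagents that add atoms: none
Why: Luche 1,2-reduction: hydride adds to the C6 carbonyl from the face anti to the axial C10 and C4 methyls, giving the axial 6-alcohol cis to the C10 methyl (6S) without touching the acetate or the diene.

Step 14
Reactants: 18 (5R,6S,9S,10S,12E)-6-hydroxylabda-7,12,14-trien-17-yl acetate
Product: 19 (5R,6S,9S,10S,12E)-labda-7,12,14-triene-6,17-diyl diacetate
Conditions: Ac2O, Et3N, DMAP, CH2Cl2, rt to 40 °C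
Reagents that add atoms: acetic anhydride CC(=O)OC(C)=O
Why: DMAP-catalysed acyl transfer acetylates the hindered axial secondary alcohol to give the target; no stereocentre changes.

**Compound list**
1 | 2,2,6-trimethylcyclohexan-1-one (racemic) | CC1CCCC(C)(C)C1=O | starting material
2 | prop-2-en-1-yl carbonochloridate (allyl chloroformate) | C=CCOC(Cl)=O | starting material
3 | prop-2-en-1-yl 2,6,6-trimethylcyclohex-1-en-1-yl carbonate | CC1=C(OC(=O)OCC=C)C(C)(C)CCC1 | intermediate
4 | (6S)-2,2,6-trimethyl-6-(prop-2-en-1-yl)cyclohexan-1-one | C=CC[C@]1(C)CCCC(C)(C)C1=O | intermediate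
5 | (8S)-4,4,8-trimethyl-8-(prop-2-en-1-yl)-1-oxaspiro[2.5]octane, both epimers at the spiro carbon | C=CC[C@]1(C)CCCC(C)(C)C12CO2 | intermediate
6 | (6S)-2,2,6-trimethyl-6-(prop-2-en-1-yl)cyclohexane-1-carbaldehyde, both C1 epimers | C=CC[C@]1(C)CCCC(C)(C)C1C=O | intermediate
7 | (6S)-2,2,6-trimethyl-6-(2-oxopropyl)cyclohexane-1-carbaldehyde, both C1 epimers | CC(=O)C[C@]1(C)CCCC(C)(C)C1C=O | intermediate
8 | (4aR,8aS)-5,5,8a-trimethyl-4a,5,6,7,8,8a-hexahydronaphthalen-2(1H)-one | C1C(=O)C=C[C@@H]2C(C)(C)CCC[C@@]12C | intermediate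
9 | (2E)-3-methylpent-2-en-4-yn-1-ol | C#C/C(C)=C/CO | starting material
10 | (2E)-3-methylpenta-2,4-dien-1-ol | C=C/C(C)=C/CO | intermediate
11 | (3E)-5-bromo-3-methylpenta-1,3-diene | C=C/C(C)=C/CBr | intermediate
12 | (5R,9R,10R,12E)-17-norlabda-6,12,14-trien-8-one (C9 epimer, not isolated) | C=C/C(C)=C/C[C@H]1C(=O)C=C[C@@H]2C(C)(C)CCC[C@@]12C | intermediate
13 | (5R,9S,10R,12E)-17-norlabda-6,12,14-trien-8-one | C=C/C(C)=C/C[C@@H]1C(=O)C=C[C@@H]2C(C)(C)CCC[C@@]12C | intermediate
14 | (5R,8R,9S,10R,12E)-17-[dimethyl(propan-2-yloxy)silyl]labda-6,12,14-trien-8-ol (not isolated) | C=C/C(C)=C/C[C@@H]1[C@@](O)(C[Si](C)(C)OC(C)C)C=C[C@@H]2C(C)(C)CCC[C@@]12C | intermediate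
15 | (5R,8R,9S,10R,12E)-labda-6,12,14-triene-8,17-diol | C=C/C(C)=C/C[C@@H]1[C@@](O)(CO)C=C[C@@H]2C(C)(C)CCC[C@@]12C | intermediate
16 | (5R,8R,9S,10R,12E)-8-hydroxylabda-6,12,14-trien-17-yl acetate | C=C/C(C)=C/C[C@@H]1[C@@](O)(COC(C)=O)C=C[C@@H]2C(C)(C)CCC[C@@]12C | intermediate
17 | (5R,9S,10S,12E)-6-oxolabda-7,12,14-trien-17-yl acetate | C=C/C(C)=C/C[C@@H]1C(COC(C)=O)=CC(=O)[C@@H]2C(C)(C)CCC[C@@]12C | intermediate
18 | (5R,6S,9S,10S,12E)-6-hydroxylabda-7,12,14-trien-17-yl acetate | C=C/C(C)=C/C[C@@H]1C(COC(C)=O)=C[C@H](O)[C@@H]2C(C)(C)CCC[C@@]12C | intermediate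
19 | (5R,6S,9S,10S,12E)-labda-7,12,14-triene-6,17-diyl diacetate | C=C/C(C)=C/C[C@@H]1C(COC(C)=O)=C[C@H](OC(C)=O)[C@@H]2C(C)(C)CCC[C@@]12C | target

**Step count**
Total: 14 steps. Longest linear sequence: 12 steps (steps 1–6 and 9–14). The enantiomeric excess set in step 2 is carried through; no later step can erode it.

**Three steps most likely to fail, with fallbacks**

Step 3 (methylene transfer to a ketone flanked by two quaternary carbons). The fallback sets out from 4 and builds the epoxide by olefination and then electrophilic epoxidation. Me3SiCH2Li with CeCl3 adds to the carbonyl to give (6S)-2,2,6-trimethyl-6-(prop-2-en-1-yl)-1-[(trimethylsilyl)methyl]cyclohexan-1-ol F1. KH then effects Peterson elimination to (1S)-1,3,3-trimethyl-2-methylidene-1-(prop-2-en-1-yl)cyclohexane F2. One equivalent of m-chloroperbenzoic acid epoxidises the more electron-rich 1,1-disubstituted double bond in preference to the monosubstituted allyl alkene, and the route is rejoined at 5.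

Step 9 (alkylation at C9 and inversion of the new centre by kinetic protonation). The fallback sets out from 8 and 10 and makes the C9 enolate by hydride addition instead of deprotonation. MnO2 oxidises 10 to (2E)-3-methylpenta-2,4-dienal F3. Claisen–Schmidt condensation of 8 with this aldehyde (KOH, MeOH) gives (4aR,8aR)-5,5,8a-trimethyl-1-[(2E)-3-methylpenta-2,4-dien-1-ylidene]-4a,5,6,7,8,8a-hexahydronaphthalen-2(1H)-one F4. Conjugate hydride delivery to the exocyclic terminus (C11) with K[BH(sec-Bu)3] at −78 °C generates the tetrasubstituted C8/C9 enolate directly, and a cold acetic acid quench protonates C9 anti to the angular methyl. The route is rejoined at 13. Competing hydride addition at C6 or along the diene is the risk of this fallback.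

Step 12 (oxidative transposition of a crowded tertiary allylic alcohol next to a diene). The fallback sets out from 16 and separates the oxygen shift from the oxidation. Catalytic Ph3SiOReO3 in Et2O at −50 to 0 °C effects a redox-neutral 1,3-hydroxyl shift to (5R,9S,10S,12E)-6-hydroxylabda-7,12,14-trien-17-yl acetate F5, formed as a mixture of C6 epimers. MnO2 then oxidises this secondary allylic alcohol to the enone, whichever epimer is present, and the route is rejoined at 17.

**Further compounds**
F1 | step 3 | (6S)-2,2,6-trimethyl-6-(prop-2-en-1-yl)-1-[(trimethylsilyl)methyl]cyclohexan-1-ol (C1 epimers) | C=CC[C@]1(C)CCCC(C)(C)C1(O)C[Si](C)(C)C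
F2 | step 3 | (1S)-1,3,3-trimethyl-2-methylidene-1-(prop-2-en-1-yl)cyclohexane | C=CC[C@]1(C)CCCC(C)(C)C1=C
F3 | step 9 | (2E)-3-methylpenta-2,4-dienal | C=C/C(C)=C/C=O
F4 | step 9 | (4aR,8aR)-5,5,8a-trimethyl-1-[(2E)-3-methylpenta-2,4-dien-1-ylidene]-4a,5,6,7,8,8a-hexahydronaphthalen-2(1H)-one | C=C/C(C)=C/C=C1C(=O)C=C[C@@H]2C(C)(C)CCC[C@@]12C
F5 | step 12 | (5R,9S,10S,12E)-6-hydroxylabda-7,12,14-trien-17-yl acetate (C6 epimers) | C=C/C(C)=C/C[C@@H]1C(COC(C)=O)=CC(O)[C@@H]2C(C)(C)CCC[C@@]12C
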